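In a one-step world, where substrate and reagent simply meet, the rate is proportional to each, so doubling the reagent doubles the rate. Does this flask live there?

| setting | beta | zeta | gamma | flask |
|---|---|---|---|---|
| substrate | 10 mM | 15 mM | 20 mM | 20 mM |
| reagent | 60 mM | 60 mM | 30 mM | 60.0 mM |
| free catalyst | 12 µM | 12 µM | 12 µM | 12 µM |
| impurity | 2.3 µM | 2.3 µM | 2.3 µM | 2.3 µM |
| remark | run made earlier | run made earlier | run made earlier |  |

| run | time / min | product / % | substrate / % |
|---|---|---|---|
| beta | 8.00 | 0.2 | 97.4 |
| beta | 15.0 | 2.8 | 96.7 |
| beta | 25.0 | 4.9 | 93.8 |
| beta | 40.0 | 9.0 | 91.9 |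
| beta | 60.0 | 13.8 | 86.7 |
| beta | 120 | 25.7 | 72.9 |
| zeta | 8.00 | 1.6 | 99.0 |
| zeta | 15.0 | 1.5 | 96.9 |
| zeta | 25.0 | 4.7 | 93.7 |
| zeta | 40.0 | 9.1 | 93.6 |
| zeta | 60.0 | 11.6 | 87.0 |
| zeta | 120 | 24.2 | 77.6 |
| gamma | 8.00 | 0.6 | 97.4 |
| gamma | 15.0 | 0.6 | 97.8 |
| gamma | 30.0 | 3.5 | 96.3 |
| gamma | 60.0 | 7.0 | 93.2 |
| gamma | 120 | 15.1 | 86.5 |

(readings scatter by 1 percentage point)

- no earlier run changes the charge of free catalyst; that part of a forecast is a guess

- apparent order in reagent when 20% of the substrate are converted (percent change of the rate of making product for one percent more reagent charged)
- apparent order in free catalyst when 20% of the substrate are converted (percent change of the rate of making product for one percent more free catalyst charged)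

*Which run speaks about reagent?* Gamma does, with the flask's substrate and half its reagent. But gamma has no partner, since beta and zeta have the flask's reagent and less substrate.

*So what comes first?* The substrate order. At 120 min, beta has made 25.7% of 10 mM and zeta 24.2% of 15 mM. Comparing these amounts of product against the two charges gives an order of 0.852, which is a reading.

*And then?* I carry zeta up to the flask's substrate. With that order, the percent made at 120 min shifts to 23.2%, and gamma read 15.1% at that time.

*What do you conclude?* The logarithm of that ratio over the logarithm of the reagent ratio gives 0.619. This is the percent change of percent made per percent change of reagent, read between gamma and zeta carried to gamma's substrate, and I call it the doubling exponent. It is my own estimate for the reagent order; the one-step world would give 1.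

*Isn't that scatter?* Partly: gamma's reading carries 1 percentage point on 15.1%, so the second digit is not firm. It is also a mean between the two reagent charges, not a slope at the flask's charge.

*And the catalyst?* No earlier run changes its charge, so I have no reading.

The forecast gives 0.93 for reagent and 1.15 for free catalyst. It holds that “the rate is about first order in substrate”, and its reagent order stands above my exponent.

The simulation gives 0.51 for reagent and 1.2 for free catalyst. The forecast's reagent order is 1.82 times too high, while its catalyst order agrees within the tolerance.

    free catalyst + impurity → spent catalyst (k = 2.30 × 10⁵ M⁻¹ min⁻¹)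
    substrate + free catalyst ⇌ catalyst intermediate A (K = 78.0 M⁻¹, k = 580 M⁻¹ min⁻¹)
    reagent + catalyst intermediate A ⇌ catalyst intermediate B (K = 35.0 M⁻¹, k = 290 M⁻¹ min⁻¹)
    catalyst intermediate C → free catalyst + product (k = 60.0 min⁻¹)
    catalyst intermediate B → released group + catalyst intermediate C (k = 25.0 min⁻¹)

The flask reached 20% conversion after 1.98 h, and gamma read 15.1% product at 120 min. Taking product as conversion and these two times as equal, the doubling exponent between them reads 0.405. At 1.50 h the flask holds 43.9% of its catalyst as free catalyst and 21.7% as catalyst intermediate A. Reckoned from the flask's amounts at that moment and the forward rate constants, the forward rate of substrate with free catalyst, over the forward rate of reagent with catalyst intermediate A, is 1.20.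

The data are calculated with constants of no real substance, noise included.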